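The readings were computed for substances that don't exist; noise was put on by code.

The decision for this flask is to add Z at 6.0 d, and the reckoning below has to earn it.

| setting | Thursday's | Wednesday's | flask |
|---|---|---|---|
| D | 0.10 M | 0.10 M | 0.10 M |
| Z | 0.90 µM | 0.90 µM | 0.90 µM |
| Q | 2.5 µM | 5 µM | 2.5 µM |
| remark | the very flask that is asked about, followed so far | run made earlier |  |
| time |  |  | 6.0 d |

| run | time / h | L / % | D / % |
|---|---|---|---|
| Thursday's | 12.0 | 16.6 | 83.6 |
| Thursday's | 20.0 | 21.6 | 77.9 |
| Thursday's | 25.0 | 23.5 | 76.2 |
| Thursday's | 40.0 | 28.0 | 72.5 |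
| Thursday's | 60.0 | 30.9 | 69.1 |
| Thursday's | 96.0 | 33.7 | 66.4 |
| Thursday's | 144 | 36.8 | 63.1 |
| Wednesday's | 1.50 | 3.2 | 96.6 |
| Wednesday's | 3.00 | 5.0 | 94.3 |
| Wednesday's | 5.00 | 7.8 | 92.4 |
| Wednesday's | 6.00 | 9.0 | 91.4 |
| Wednesday's | 8.00 | 9.9 | 90.3 |
| Wednesday's | 10.0 | 11.0 | 89.2 |
| Wednesday's | 12.0 | 12.2 | 88.1 |

(standard deviation of a reading: 0.3 percentage points)

- L, in percent of the D first charged, at 6.0 d
- what to do for the largest gain in L; "none" if nothing gains more than 2 percentage points (dusk / winter / summer / dawn / none)
- L present, with what was taken out counted in, in percent of the D first charged, after summer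
- L present, with what was taken out counted in, in percent of the D first charged, after dawn

- dusk: at 6.0 d take out 90% of the L then present, then wait 40 h
- winter: at 6.0 d add D, 50.0% of the amount charged, then wait 40 h
- summer: at 6.0 d add Z, 100% of the amount charged, then wait 40 h
- dawn: change nothing and wait 40 h more

- what is taken out of L is counted as made
- what may be going on: D + Z -> L + Z; Z + Q <-> X
- additions bring no volume worth counting

Has Thursday's flask stopped? Its last reading stands at the asked time, so L now is 36.8%. L rose 21.4 times more slowly over the last interval than over the first. That factor is larger than the ratio of D charged to D left, 1.58, so in Thursday's flask the catalyst has faded as well. Continuing that last slope, dawn gains 2.6 percentage points.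

What took the catalyst? With twice the c_Q, Wednesday's flask had made 12.2% by 12.0 h, against 16.6% on Thursday, so Q removes Z as X. The measure is the spare Q, c_Q charged minus c_Z charged: 1.60 µM here. Z is thus the limiting reagent of the binding.

What can the options do? Dusk touches neither Z nor Q, so it counts as dawn. With the rate taken proportional to c_D, winter gains 4.6 points. The summer dose is smaller than the spare Q, so Q can still bind it, but not at once. The same amount of Z made 28.0% in Thursday's first 40 h. Scaled to the D left, that is 18 points, and with the tail, summer is reckoned at 57.1%, a reckoned gain larger than those of the other options.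

The forecast says 36.8% now, summer as the choice, 61% after summer (above the figure reckoned here) and 39.3% after dawn, holding that “Fresh Z outruns the remaining free Q”.

The flask gives 36.9% now and summer as the choice, with 57.3% after summer, a gain of 20 points, and 39.4% after dawn.

    D + Z → L + Z, rate k1*[D]^2*[Z]/(1 + ([D]/Kh1)^2) (0.110 M, k = 4.50 × 10⁵ M⁻² h⁻¹)
    Z + Q ⇌ X (K = 1.10 × 10⁷ M⁻¹, k = 30000 M⁻¹ h⁻¹)

At 144 h this flask holds 94.7% of its catalyst as X, outside the working round, while D stands at 63.1%. Q stands at 65.9% of its charge, and the spare Q reckons 64.0%. In the neighbouring flask, charged with 3.6 × 10⁻⁶ M of Z and otherwise the same, the sign turns: charged Z exceeds charged Q by 1.10 µM, which reckons 30.6% of the Z free. At 144 h that flask holds 35.2% of its Z free and 6.74% of its Q, and L stands at 89.9%.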